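**Plan**
1. Retrosynthetic cuts, in order: the coumarate C(=O)–O bond, the aryl–C(=O) bond of the 2,5-dihydroxyphenyl ketone, the C6–CH2 bond to the side chain, the ring bond O1–C7, then C6–C7, C4=C5 and C2–C3 back to malic acid.
2. Enabling feature: in the 2,3,4,7-tetrahydrooxepine (O1, quaternary C2, C3, C4, C5=C6, C7H2), C7 lies between O1 and sp2 C6. If C6 is read as a ketone, C7 becomes the carbon of a diazomethyl ketone. The crowded, carboxyl-flanked tertiary O1–H can then be etherified by a metal carbenoid without base.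
3. Forward, first half: D-malic acid → cis-pivalaldehyde dioxolanone → allylation → Weinreb amide arm → cross-metathesis and hydrogenation (C4–C6) → diazo ketone (C7) → release of the hydroxy ester → Rh(II) closure of the only new ring, as an oxepan-6-one.
4. Forward, second half: enol triflate on the C5 side, B-alkyl Suzuki coupling with the side chain (fixes C5=C6), aryl Grignard addition to the amide, coumaroylation, and one fluoride step that removes every silicon group.
5. Stereochemistry: C2 (R) comes from D-malic acid by self-regeneration of stereocentres, with allyl entering anti to tert-butyl (overall retention). The side-chain E-alkene comes from a stabilised Wittig reaction, and the coumarate E-alkene is bought.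

Key step: step 8

Remark: the C2 carboxyl travels as its 2-(trimethylsilyl)ethyl (TMSE) ester and the phenols as TBS ethers, so one fluoride treatment ends the route without touching the allylic coumarate. The dioxolanone is kept until the diazo ketone is in place, so the activated C6 acid cannot lactonise onto the tertiary hydroxyl.

**Step 1**
Reactants: 1 D-malic acid
Product: 2 [(2R,4R)-2-tert-butyl-5-oxo-1,3-dioxolan-4-yl]acetic acid (cis)
Conditions: t-BuCHO, p-TsOH (cat.), H2SO4 (cat.), pentane, reflux, Dean–Stark; recrystallisation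
Reagents that add atoms: pivalaldehyde CC(C)(C)C=O
Why: Acid-catalysed acetalisation of the α-hydroxy acid unit prefers the five-membered dioxolanone and, under thermodynamic control, its cis isomer, so the new acetal carbon (R) is set by the malate stereocentre and purified by crystallisation.

**Step 2**
Reactants: 2 cis-dioxolanone acid; 3 allyl bromide
Product: 5 [(2R,4R)-4-allyl-2-tert-butyl-5-oxo-1,3-dioxolan-4-yl]acetic acid, via dilithio enolate 4 (not isolated)
Conditions: LiHMDS (2.2 equiv), THF, −78 °C; 3, −78 → −20 °C; 1 M HCl work-up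
Reagents that add atoms: none
Why: In this self-regeneration-of-stereocentres enolate alkylation the planar enolate is attacked anti to the tert-butyl group, so allyl takes the place of H with overall retention and the quaternary carbon is (R).

**Step 3**
Reactants: 5 allylated dioxolanone acid
Product: 6 2-[(2R,4R)-4-allyl-2-tert-butyl-5-oxo-1,3-dioxolan-4-yl]-N-methoxy-N-methylacetamide
Conditions: MeNHOMe·HCl, EDC·HCl, N-methylmorpholine (2.2 equiv), CH2Cl2, 0 °C → rt
Reagents that add atoms: N,O-dimethylhydroxylamine hydrochloride CNOC.Cl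
Why: Carbodiimide amide coupling acts on the only free carboxyl, and the weakly nucleophilic amine should leave the hindered dioxolanone carbonyl alone.

**Step 4**
Reactants: 6 allyl Weinreb amide; 7 benzyl acrylate
Product: 8 benzyl (2E)-4-[(2R,4R)-2-tert-butyl-4-{2-[methoxy(methyl)amino]-2-oxoethyl}-5-oxo-1,3-dioxolan-4-yl]but-2-enoate
Conditions: 7 (3 equiv), Hoveyda–Grubbs II (3 mol %), CH2Cl2, 40 °C
Reagents that add atoms: none
Why: Olefin cross-metathesis of a terminal (type I) alkene with an acrylate (type II) favours the hetero-coupled E-enoate, and the alkene geometry is erased in the next step.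

**Step 5**
Reactants: 8 benzyl enoate
Product: 9 4-[(2R,4R)-2-tert-butyl-4-{2-[methoxy(methyl)amino]-2-oxoethyl}-5-oxo-1,3-dioxolan-4-yl]butanoic acid
Conditions: H2 (1 atm), 10 % Pd/C, EtOAc, rt
Reagents that add atoms: none
Why: Heterogeneous catalytic hydrogenation saturates the enoate and hydrogenolyses the benzyl ester in one operation, while the acetal and the amide N–O bond are inert at this pressure.

**Step 6**
Reactants: 9 dioxolanone butanoic acid
Product: 11 2-[(2R,4R)-2-tert-butyl-4-(5-diazo-4-oxopentyl)-5-oxo-1,3-dioxolan-4-yl]-N-methoxy-N-methylacetamide, via isobutyl mixed anhydride 10 (not isolated)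
Conditions: i-BuOCOCl, N-methylmorpholine, THF, −20 °C; then CH2N2, Et2O, 0 °C → rt
Reagents that add atoms: diazomethane C=[N+]=[N-]
Why: Acylation of diazomethane by a mixed carbonic anhydride (first stage of the Arndt–Eistert sequence) gives the terminal diazo ketone, and the activated acid cannot form a δ-lactone because the tertiary oxygen is still part of the dioxolanone.

**Step 7**
Reactants: 11 dioxolanone diazo ketone
Product: 12 2-(trimethylsilyl)ethyl (2R)-7-diazo-2-hydroxy-2-{2-[methoxy(methyl)amino]-2-oxoethyl}-6-oxoheptanoate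
Conditions: TMSCH2CH2OH (10 equiv), n-BuLi (0.3 equiv), THF, 0 °C; pH 7 buffer
Reagents that add atoms: 2-(trimethylsilyl)ethanol C[Si](C)(C)CCO
Why: Alkoxide-catalysed alcoholysis of the dioxolanone gives the ester, and the hemiacetal collapses with loss of pivalaldehyde, under conditions that terminal diazo ketones, the Weinreb amide and the non-epimerisable quaternary carbon tolerate.

**Step 8**
Reactants: 12 hydroxy diazo ketone
Product: 13 2-(trimethylsilyl)ethyl (2R)-2-{2-[methoxy(methyl)amino]-2-oxoethyl}-6-oxooxepane-2-carboxylate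
Conditions: Rh2(OAc)4 (1 mol %), CH2Cl2, reflux, slow addition of 12 (final about 5 mM), Ar
Reagents that add atoms: none
Why: Rh2(OAc)4 expels N2 from the diazomethyl ketone to give an electrophilic rhodium carbenoid at C7; the lone pair of the tertiary hydroxyl O1 adds to it, and the oxonium ylide collapses by proton transfer with release of the catalyst, which forms O1–C7 and leaves the ketone at C6. The closest known reaction type is the rhodium(II)-catalysed intramolecular O–H insertion of ω-hydroxy α-diazo carbonyl compounds, an established entry to 3-oxo-oxepanes. The seven-membered ring closes by attack of O1 on the terminal carbenoid carbon, formally a 7-exo closure because the breaking Rh=C bond lies outside the new ring, and the fully substituted C2 helps through a Thorpe–Ingold effect. No stereocentre is created (C7 becomes CH2), and quaternary C2 is untouched because no alkoxide is ever present, so retro-aldol or β-elimination next to the ester cannot start. The step needs O–H insertion to win over 1,5-C–H insertion at C3 (cyclopentanone), over capture by the ester or amide carbonyl oxygens, and over bimolecular carbene reactions. The hydroxyl lone pair is by far the best nucleophile, the C3–H bonds are inductively deactivated by the oxygenated, ester-bearing C2, the carbonyl oxygens would need eight- and nine-membered ylides, and slow addition at high dilution suppresses dimers.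

**Step 9**
Reactants: 13 oxepan-6-one
Product: 15 2-(trimethylsilyl)ethyl (2R)-2-{2-[methoxy(methyl)amino]-2-oxoethyl}-6-{[(trifluoromethyl)sulfonyl]oxy}-2,3,4,7-tetrahydrooxepine-2-carboxylate, via lithium C5-enolate 14 (not isolated)
Conditions: LiHMDS (1.1 equiv), THF, −78 °C; Comins reagent, −78 → −40 °C; H2O quench
Reagents that add atoms: N-(5-chloro-2-pyridyl)bis(trifluoromethanesulfonimide) FC(F)(F)S(=O)(=O)N(c1ccc(Cl)cn1)S(=O)(=O)C(F)(F)F
Why: In this kinetic enolisation and O-triflation a lithium amide at −78 °C should take a C5 proton rather than a C7 proton, because an enolate on the C7 side is destabilised by the O1 lone pairs (as with simpler 3-oxo cyclic ethers), and LiHMDS is too weak a base to deprotonate the amide arm.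

**Step 10**
Reactants: 16 acrolein; 17 ethyl 2-(triphenylphosphoranylidene)propanoate
Product: 18 ethyl (2E)-2-methylpenta-2,4-dienoate
Conditions: CH2Cl2, 0 °C → rt
Reagents that add atoms: none
Why: Wittig olefination with a stabilised α-methyl ylide gives the E-trisubstituted enoate, which sets the side-chain alkene geometry.

**Step 11**
Reactants: 18 dienoate
Product: 19 (2E)-2-methylpenta-2,4-dien-1-ol
Conditions: DIBAL-H (2.2 equiv), CH2Cl2, −78 °C; Rochelle salt work-up
Reagents that add atoms: none
Why: DIBAL-H reduces the conjugated ester by 1,2-addition to the allylic alcohol without touching the diene or its geometry.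

**Step 12**
Reactants: 19 dienol
Product: 20 tert-butyl(dimethyl){[(2E)-2-methylpenta-2,4-dien-1-yl]oxy}silane
Conditions: TBSCl, imidazole, CH2Cl2, 0 °C → rt
Reagents that add atoms: tert-butyldimethylsilyl chloride CC(C)(C)[Si](C)(C)Cl
Why: Standard imidazole-promoted silylation of a primary alcohol gives an ether that withstands borane, palladium and Grignard chemistry.

**Step 13**
Reactants: 15 enol triflate; 20 silyloxy diene
Product: 22 2-(trimethylsilyl)ethyl (2R)-6-[(3E)-5-{[tert-butyl(dimethyl)silyl]oxy}-4-methylpent-3-en-1-yl]-2-{2-[methoxy(methyl)amino]-2-oxoethyl}-2,3,4,7-tetrahydrooxepine-2-carboxylate, via homoallylic B-alkyl-9-BBN 21 (not isolated)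
Conditions: 20 (1.5 equiv), 9-BBN-H, THF, 0 °C → rt; then 15, PdCl2(dppf) (5 mol %), AsPh3 (5 mol %), aq. K3PO4, DMF, rt
Reagents that add atoms: none
Why: 9-BBN hydroborates only the monosubstituted terminus of the diene (anti-Markovnikov, with the trisubstituted alkene too hindered), and the B-alkyl Suzuki–Miyaura coupling of the homoallylic borane with the vinyl triflate forms C6–CH2 with the ring alkene fixed at C5=C6.

**Step 14**
Reactants: 23 bromohydroquinone
Product: 24 2-bromo-1,4-bis{[tert-butyl(dimethyl)silyl]oxy}benzene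
Conditions: TBSCl (2.5 equiv), imidazole, DMF, rt
Reagents that add atoms: tert-butyldimethylsilyl chloride CC(C)(C)[Si](C)(C)Cl
Why: Routine bis-silylation of the phenols gives fluoride-labile protection that carries no acidic or electrophilic site.

**Step 15**
Reactants: 22 Weinreb amide; 24 aryl bromide
Product: 27 2-(trimethylsilyl)ethyl (2R)-2-[2-(2,5-bis{[tert-butyl(dimethyl)silyl]oxy}phenyl)-2-oxoethyl]-6-[(3E)-5-{[tert-butyl(dimethyl)silyl]oxy}-4-methylpent-3-en-1-yl]-2,3,4,7-tetrahydrooxepine-2-carboxylate, via aryl Grignard 25 (not isolated), via magnesium hemiaminal chelate 26 (not isolated)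
Conditions: 24 (2 equiv), Mg, I2 (trace), THF, 50 °C; then 22, THF, −20 → 0 °C; pH 7 buffer
Reagents that add atoms: none
Why: In this Weinreb ketone synthesis the chelated tetrahedral adduct prevents over-addition, the magnesium reagent (unlike the lithium one) should not suffer O-to-C silyl migration, and the TMSE ester on the quaternary carbon is far more hindered than the amide on a CH2 group.

**Step 16**
Reactants: 27 tris-TBS aryl ketone
Product: 28 2-(trimethylsilyl)ethyl (2R)-2-[2-(2,5-bis{[tert-butyl(dimethyl)silyl]oxy}phenyl)-2-oxoethyl]-6-[(3E)-5-hydroxy-4-methylpent-3-en-1-yl]-2,3,4,7-tetrahydrooxepine-2-carboxylate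
Conditions: CSA (10 mol %), MeOH/CH2Cl2, 0 °C
Reagents that add atoms: none
Why: Acid-catalysed methanolysis cleaves a primary alkyl TBS ether much faster than aryl TBS ethers, which resist acid, and the TMSE ester is unaffected.

**Step 17**
Reactants: 29 p-coumaric acid
Product: 31 (2E)-3-(4-{[tert-butyl(dimethyl)silyl]oxy}phenyl)prop-2-enoic acid, via bis-silylated coumarate 30 (not isolated)
Conditions: TBSCl (2.3 equiv), imidazole, DMF, rt; then AcOH/THF/H2O, rt
Reagents that add atoms: tert-butyldimethylsilyl chloride CC(C)(C)[Si](C)(C)Cl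
Why: Persilylation followed by mild hydrolysis exploits the much greater lability of a silyl ester over an aryl silyl ether.

**Step 18**
Reactants: 28 allylic alcohol; 31 TBS-coumaric acid
Product: 32 fully silylated target: TMSE ester, three aryl TBS ethers, (E)-coumarate on the side-chain CH2O
Conditions: 31 (1.3 equiv), EDC·HCl, DMAP (cat.), CH2Cl2, 0 °C → rt
Reagents that add atoms: none
Why: Steglich-type esterification acylates the only free hydroxyl, an unhindered primary allylic alcohol, and no competing carboxyl is present because C2–CO2H is still masked.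

**Step 19**
Reactants: 32 fully silylated target
Product: 33 CNP0602535.1, (2R)-2-[2-(2,5-dihydroxyphenyl)-2-oxoethyl]-6-[(3E)-5-{[(2E)-3-(4-hydroxyphenyl)prop-2-enoyl]oxy}-4-methylpent-3-en-1-yl]-2,3,4,7-tetrahydrooxepine-2-carboxylic acid
Conditions: TASF (6 equiv), degassed DMF, 0 °C → rt, Ar; cold 0.1 M HCl/brine work-up
Reagents that add atoms: none
Why: Fluoride-induced desilylation frees the three phenols and fragments the β-silylethyl ester to the acid under nearly non-basic conditions, and the ortho-phenoxide formed first lowers the acidity of the ketone α-CH2, which guards against β-elimination of O1.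

**Compound list**
1 | D-malic acid | O[C@H](CC(=O)O)C(=O)O | starting material
2 | [(2R,4R)-2-tert-butyl-5-oxo-1,3-dioxolan-4-yl]acetic acid | CC(C)(C)[C@@H]1O[C@H](CC(=O)O)C(=O)O1 | intermediate
3 | allyl bromide | C=CCBr | starting material
4 | dilithio enolate-carboxylate of 2 | CC(C)(C)[C@@H]1OC(CC(=O)[O-])=C([O-])O1.[Li+].[Li+] | intermediate
5 | [(2R,4R)-4-allyl-2-tert-butyl-5-oxo-1,3-dioxolan-4-yl]acetic acid | CC(C)(C)[C@@H]1O[C@](CC=C)(CC(=O)O)C(=O)O1 | intermediate
6 | allyl dioxolanone Weinreb amide | CC(C)(C)[C@@H]1O[C@](CC=C)(CC(=O)N(C)OC)C(=O)O1 | intermediate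
7 | benzyl acrylate | C=CC(=O)OCc1ccccc1 | starting material
8 | benzyl (E)-enoate from cross-metathesis | CC(C)(C)[C@@H]1O[C@](C/C=C/C(=O)OCc2ccccc2)(CC(=O)N(C)OC)C(=O)O1 | intermediate
9 | dioxolanone butanoic acid | CC(C)(C)[C@@H]1O[C@](CCCC(=O)O)(CC(=O)N(C)OC)C(=O)O1 | intermediate
10 | isobutyl carbonic mixed anhydride of 9 | CC(C)(C)[C@@H]1O[C@](CCCC(=O)OC(=O)OCC(C)C)(CC(=O)N(C)OC)C(=O)O1 | intermediate
11 | dioxolanone diazo ketone | CC(C)(C)[C@@H]1O[C@](CCCC(=O)C=[N+]=[N-])(CC(=O)N(C)OC)C(=O)O1 | intermediate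
12 | TMSE (2R)-7-diazo-2-hydroxy-2-(Weinreb amidomethyl)-6-oxoheptanoate | C[Si](C)(C)CCOC(=O)[C@](O)(CC(=O)N(C)OC)CCCC(=O)C=[N+]=[N-] | intermediate
13 | TMSE (2R)-2-(Weinreb amidomethyl)-6-oxooxepane-2-carboxylate | C[Si](C)(C)CCOC(=O)[C@]1(CC(=O)N(C)OC)CCCC(=O)CO1 | intermediate
14 | lithium C5=C6 enolate of 13 | C[Si](C)(C)CCOC(=O)[C@]1(CC(=O)N(C)OC)CCC=C([O-])CO1.[Li+] | intermediate
15 | C6 enol triflate (C5=C6) | C[Si](C)(C)CCOC(=O)[C@]1(CC(=O)N(C)OC)CCC=C(OS(=O)(=O)C(F)(F)F)CO1 | intermediate
16 | acrolein | C=CC=O | starting material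
17 | ethyl 2-(triphenylphosphoranylidene)propanoate | CCOC(=O)C(C)=P(c1ccccc1)(c1ccccc1)c1ccccc1 | starting material
18 | ethyl (2E)-2-methylpenta-2,4-dienoate | C=C/C=C(\C)C(=O)OCC | intermediate
19 | (2E)-2-methylpenta-2,4-dien-1-ol | C=C/C=C(\C)CO | intermediate
20 | TBS ether of 19 | C=C/C=C(\C)CO[Si](C)(C)C(C)(C)C | intermediate
21 | B-[(3E)-5-(TBSO)-4-methylpent-3-en-1-yl]-9-BBN | C/C(=C\CCB1C2CCCC1CCC2)CO[Si](C)(C)C(C)(C)C | intermediate
22 | Suzuki product (TMSE ester, Weinreb amide, side-chain OTBS) | C[Si](C)(C)CCOC(=O)[C@]1(CC(=O)N(C)OC)CCC=C(CC/C=C(\C)CO[Si](C)(C)C(C)(C)C)CO1 | intermediate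
23 | bromohydroquinone | Oc1ccc(O)c(Br)c1 | starting material
24 | 2-bromo-1,4-bis(TBSO)benzene | CC(C)(C)[Si](C)(C)Oc1ccc(O[Si](C)(C)C(C)(C)C)c(Br)c1 | intermediate
25 | 2,5-bis(TBSO)phenylmagnesium bromide | CC(C)(C)[Si](C)(C)Oc1ccc(O[Si](C)(C)C(C)(C)C)c([Mg]Br)c1 | intermediate
26 | magnesium hemiaminal chelate (new carbon unassigned) | C[Si](C)(C)CCOC(=O)[C@]1(CC(O[Mg]Br)(N(C)OC)c2cc(O[Si](C)(C)C(C)(C)C)ccc2O[Si](C)(C)C(C)(C)C)CCC=C(CC/C=C(\C)CO[Si](C)(C)C(C)(C)C)CO1 | intermediate
27 | aryl ketone, tris-TBS, TMSE ester | C[Si](C)(C)CCOC(=O)[C@]1(CC(=O)c2cc(O[Si](C)(C)C(C)(C)C)ccc2O[Si](C)(C)C(C)(C)C)CCC=C(CC/C=C(\C)CO[Si](C)(C)C(C)(C)C)CO1 | intermediate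
28 | allylic alcohol, bis-aryl-TBS, TMSE ester | C[Si](C)(C)CCOC(=O)[C@]1(CC(=O)c2cc(O[Si](C)(C)C(C)(C)C)ccc2O[Si](C)(C)C(C)(C)C)CCC=C(CC/C=C(\C)CO)CO1 | intermediate
29 | p-coumaric acid | OC(=O)/C=C/c1ccc(O)cc1 | starting material
30 | TBS (E)-4-(TBSO)cinnamate | CC(C)(C)[Si](C)(C)OC(=O)/C=C/c1ccc(O[Si](C)(C)C(C)(C)C)cc1 | intermediate
31 | (E)-4-(TBSO)cinnamic acid | OC(=O)/C=C/c1ccc(O[Si](C)(C)C(C)(C)C)cc1 | intermediate
32 | fully silylated target | C[Si](C)(C)CCOC(=O)[C@]1(CC(=O)c2cc(O[Si](C)(C)C(C)(C)C)ccc2O[Si](C)(C)C(C)(C)C)CCC=C(CC/C=C(\C)COC(=O)/C=C/c2ccc(O[Si](C)(C)C(C)(C)C)cc2)CO1 | intermediate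
33 | CNP0602535.1 | C/C(=C\CCC1=CCC[C@@](CC(=O)c2cc(O)ccc2O)(C(=O)O)OC1)COC(=O)/C=C/c1ccc(O)cc1 | target

**Step count**
Total: 19 steps.
Longest linear sequence: 14 steps (steps 1–9, 13, 15, 16, 18, 19, from D-malic acid).

**Steps most likely to fail**

1. Step 9, regiochemistry of enolisation.
   - What may go wrong: proton removal at C7, or equilibration of the two enolates before sulfonylation, would place the double bond toward O1.
   - Fallback: it sets out from 13. Aerobic palladium(II) dehydrogenation (Pd(TFA)2, DMSO, O2, AcOH, warm) can only act on the C5 side, because a palladium enolate at C7 has no β-hydrogen. It should give 2-(trimethylsilyl)ethyl (2R)-2-{2-[methoxy(methyl)amino]-2-oxoethyl}-6-oxo-2,3,6,7-tetrahydrooxepine-2-carboxylate F5.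
   - Conjugate reduction with L-Selectride (THF, −78 °C) then generates the C5=C6 enolate regiospecifically. Trapping it in the same flask with Comins reagent rejoins the route at 15.

2. Step 8, diversion of the carbenoid.
   - What may go wrong: the hindered, electron-poor and hydrogen-bonded hydroxyl may attack too slowly. C–H insertion at C3, carbene dimerisation or capture of traces of water could then take over.
   - Fallback: it sets out from 9 and uses a stabilised acceptor/acceptor carbenoid, the substrate class on which oxepanone formation by O–H insertion is best documented.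
   - Masamune–Brooks homologation (CDI, then magnesium monobenzyl malonate, THF) gives benzyl 6-[(2R,4R)-2-tert-butyl-4-{2-[methoxy(methyl)amino]-2-oxoethyl}-5-oxo-1,3-dioxolan-4-yl]-3-oxohexanoate F1.
   - A slight excess of lithium 2-(trimethylsilyl)ethoxide opens the dioxolanone while the β-keto ester is masked as its enolate. This gives 8-benzyl 1-[2-(trimethylsilyl)ethyl] (2R)-2-hydroxy-2-{2-[methoxy(methyl)amino]-2-oxoethyl}-6-oxooctanedioate F2.
   - Regitz diazo transfer (p-ABSA, Et3N, MeCN) gives the 7-diazo derivative F3.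
   - Rh2(OAc)4 in hot benzene closes O1–C7 to 7-benzyl 2-[2-(trimethylsilyl)ethyl] (2R)-2-{2-[methoxy(methyl)amino]-2-oxoethyl}-6-oxooxepane-2,7-dicarboxylate F4.
   - Hydrogenolysis (H2, Pd/C, EtOAc) with gentle warming decarboxylates the β-keto acid and rejoins the route at 13.

3. Step 15, chemoselectivity of the aryl nucleophile.
   - What may go wrong: possible failures are attack on the TMSE ester, slow addition of the ortho-silyloxy Grignard reagent, base-induced loss of formaldehyde from the N-methoxy group, and deprotonation of the amide α-CH2 with β-elimination of O1.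
   - Fallback: it sets out from 22 and hides the carboxyl as its salt. TBAF (THF, rt) removes TMSE and TBS together to give (2R)-6-[(3E)-5-hydroxy-4-methylpent-3-en-1-yl]-2-{2-[methoxy(methyl)amino]-2-oxoethyl}-2,3,4,7-tetrahydrooxepine-2-carboxylic acid F6.
   - After deprotonation with LiHMDS (2 equiv), excess 25 adds only to the amide of the carboxylate–alkoxide. This gives (2R)-2-[2-(2,5-bis{[tert-butyl(dimethyl)silyl]oxy}phenyl)-2-oxoethyl]-6-[(3E)-5-hydroxy-4-methylpent-3-en-1-yl]-2,3,4,7-tetrahydrooxepine-2-carboxylic acid F7.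
   - Promoter-free esterification of the acid alone with 2-(trimethylsilyl)ethyl trichloroacetimidate (toluene, reflux) rejoins the route at 28, so step 16 is skipped.

**Further compounds**
F1 | step 8 | benzyl 6-[(2R,4R)-2-tert-butyl-4-{2-[methoxy(methyl)amino]-2-oxoethyl}-5-oxo-1,3-dioxolan-4-yl]-3-oxohexanoate | CC(C)(C)[C@@H]1O[C@](CCCC(=O)CC(=O)OCc2ccccc2)(CC(=O)N(C)OC)C(=O)O1
F2 | step 8 | 8-benzyl 1-[2-(trimethylsilyl)ethyl] (2R)-2-hydroxy-2-{2-[methoxy(methyl)amino]-2-oxoethyl}-6-oxooctanedioate | C[Si](C)(C)CCOC(=O)[C@](O)(CC(=O)N(C)OC)CCCC(=O)CC(=O)OCc1ccccc1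
F3 | step 8 | 8-benzyl 1-[2-(trimethylsilyl)ethyl] (2R)-7-diazo-2-hydroxy-2-{2-[methoxy(methyl)amino]-2-oxoethyl}-6-oxooctanedioate | C[Si](C)(C)CCOC(=O)[C@](O)(CC(=O)N(C)OC)CCCC(=O)C(=[N+]=[N-])C(=O)OCc1ccccc1
F4 | step 8 | 7-benzyl 2-[2-(trimethylsilyl)ethyl] (2R)-2-{2-[methoxy(methyl)amino]-2-oxoethyl}-6-oxooxepane-2,7-dicarboxylate (C7 unassigned) | C[Si](C)(C)CCOC(=O)[C@]1(CC(=O)N(C)OC)CCCC(=O)C(C(=O)OCc2ccccc2)O1
F5 | step 9 | 2-(trimethylsilyl)ethyl (2R)-2-{2-[methoxy(methyl)amino]-2-oxoethyl}-6-oxo-2,3,6,7-tetrahydrooxepine-2-carboxylate | C[Si](C)(C)CCOC(=O)[C@]1(CC(=O)N(C)OC)CC=CC(=O)CO1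
F6 | step 15 | (2R)-6-[(3E)-5-hydroxy-4-methylpent-3-en-1-yl]-2-{2-[methoxy(methyl)amino]-2-oxoethyl}-2,3,4,7-tetrahydrooxepine-2-carboxylic acid | OC(=O)[C@]1(CC(=O)N(C)OC)CCC=C(CC/C=C(\C)CO)CO1
F7 | step 15 | (2R)-2-[2-(2,5-bis{[tert-butyl(dimethyl)silyl]oxy}phenyl)-2-oxoethyl]-6-[(3E)-5-hydroxy-4-methylpent-3-en-1-yl]-2,3,4,7-tetrahydrooxepine-2-carboxylic acid | OC(=O)[C@]1(CC(=O)c2cc(O[Si](C)(C)C(C)(C)C)ccc2O[Si](C)(C)C(C)(C)C)CCC=C(CC/C=C(\C)CO)CO1
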